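**Retrosynthetic overview**
- Target ⇐ hydrogenolysis of two aryl benzyl ethers; CHO ⇐ CH2O‑TBDPS (desilylation, Dess–Martin oxidation); side‑chain ester ⇐ pyran acetic acid + O,O‑dibenzyl hydroxytyrosol (from 3,4‑dihydroxyphenylacetic acid).
- Dihydropyran ring (formed second) ⇐ δ‑lactone acid, by crossed Claisen formylation and acid‑promoted acyl‑lactone rearrangement in methanol.
- Key C–C bond (C4–CH2 of the acetate arm) ⇐ intermolecular Michael addition of dibenzyl malonate to a cis‑5,6‑disubstituted 5,6‑dihydropyran‑2‑one, trans to both ring substituents; then debenzylation and decarboxylation.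
- Pentenolide ring (formed first) ⇐ ring‑closing metathesis of an acrylate installed by Mitsunobu inversion on a mono‑silylated 2‑vinyl‑1,3‑diol.
- Diol ⇐ Evans syn aldol of the (S)‑4‑benzyloxazolidinone crotonate imide with acetaldehyde.

Assumption: the SMILES is taken as drawn, i.e. the (2S,3S,4S) dihydropyran with 2‑CH3/3‑CHO cis and 3‑CHO/4‑CH2CO2R trans. TBDPS = tert‑butyldiphenylsilyl, Bn = benzyl.

**Route**

Step 1
Reactants: 1 (S)-4-benzyloxazolidin-2-one; 2 (E)-but-2-enoyl chloride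
Product: 3 (S)-4-benzyl-3-[(E)-but-2-enoyl]oxazolidin-2-one
Conditions: n-BuLi, THF, −78 °C; then 2, −78 → 0 °C
Reagents that add atoms: none
Why: N‑acylation of the lithiated oxazolidinone by the acid chloride is a standard imide formation that attaches the auxiliary without touching the E‑alkene.

Step 2
Reactants: 3 (S)-4-benzyl-3-[(E)-but-2-enoyl]oxazolidin-2-one; 4 acetaldehyde
Product: 6 (S)-4-benzyl-3-[(2S,3R)-2-ethenyl-3-hydroxybutanoyl]oxazolidin-2-one, via dibutylboron Z-dienolate 5 (not isolated)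
Conditions: Bu2BOTf, Et3N, CH2Cl2, −78 → 0 °C; then 4 (freshly distilled, excess), −78 → 0 °C; pH 7 buffer, MeOH, 30% H2O2, 0 °C
Reagents that add atoms: none
Why: Evans boron aldol reaction of the crotonate imide: γ‑deprotonation gives the Z‑dienolate, which adds through its α‑carbon in a closed Zimmerman–Traxler transition state on the face away from the benzyl group, setting the α‑centre (S, the future C3) and the syn carbinol (R, to be inverted in step 5).

Step 3
Reactants: 6 (S)-4-benzyl-3-[(2S,3R)-2-ethenyl-3-hydroxybutanoyl]oxazolidin-2-one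
Product: 7 (2R,3R)-2-ethenylbutane-1,3-diol
Conditions: LiBH4, MeOH (1 equiv), THF, 0 °C; non‑aqueous work‑up (diol is water‑soluble)
Reagents that add atoms: none
Why: Reductive cleavage of the N‑acyl oxazolidinone with LiBH4 gives the primary alcohol and the recoverable auxiliary without epimerising the non‑conjugated α‑vinyl centre.

Step 4
Reactants: 7 (2R,3R)-2-ethenylbutane-1,3-diol
Product: 8 (2R,3R)-3-(TBDPS-oxymethyl)pent-4-en-2-ol
Conditions: TBDPSCl (1.05 equiv), imidazole, CH2Cl2, 0 °C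
Reagents that add atoms: tert-butylchlorodiphenylsilane (TBDPSCl), CC(C)(C)[Si](Cl)(c1ccccc1)c1ccccc1
Why: Silyl ether formation with the bulky chlorosilane is selective for the primary over the secondary hydroxyl.

Step 5
Reactants: 8 (2R,3R)-3-(TBDPS-oxymethyl)pent-4-en-2-ol
Product: 9 (2S,3R)-3-(TBDPS-oxymethyl)pent-4-en-2-yl prop-2-enoate
Conditions: acrylic acid, PPh3, DIAD, THF, 0 °C → rt
Reagents that add atoms: acrylic acid, C=CC(=O)O
Why: Mitsunobu esterification displaces the alkoxyphosphonium by acrylate in an SN2 step, inverting the carbinol to S (the future C2, now cis‑disposed to the CH2O arm in the ring to come) and installing the acrylate in the same operation.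

Step 6
Reactants: 9 (2S,3R)-3-(TBDPS-oxymethyl)pent-4-en-2-yl prop-2-enoate
Product: 10 (5R,6S)-5-(TBDPS-oxymethyl)-6-methyl-5,6-dihydro-2H-pyran-2-one (5,6‑cis)
Conditions: second-generation Grubbs catalyst RuCl2(=CHPh)(PCy3)(H2IMes) (5 mol %), CH2Cl2 (0.01 M), 40 °C
Reagents that add atoms: none
Why: Ring‑closing metathesis of an acrylate of a homoallylic alcohol closes the six‑membered unsaturated lactone with loss of ethene and leaves both stereocentres untouched.

Step 7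
Reactants: 10 (5R,6S)-5-(TBDPS-oxymethyl)-6-methyl-5,6-dihydro-2H-pyran-2-one; 11 dibenzyl malonate
Product: 12 dibenzyl 2-[(2S,3R,4R)-3-(TBDPS-oxymethyl)-2-methyl-6-oxooxan-4-yl]propanedioate
Conditions: 11 (1.5 equiv), NaH (0.3 equiv), THF, 0 °C → rt
Reagents that add atoms: none
Why: Intermolecular Michael addition of the soft malonate anion to the pentenolide occurs by axial attack on the face opposite the cis 5‑CH2OTBDPS/6‑CH3 pair, setting the new centre trans to both (the future C4); the weakly basic malonate does not deprotonate the γ‑position.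

Step 8
Reactants: 12 dibenzyl 2-[(2S,3R,4R)-3-(TBDPS-oxymethyl)-2-methyl-6-oxooxan-4-yl]propanedioate
Product: 14 2-[(2S,3R,4R)-3-(TBDPS-oxymethyl)-2-methyl-6-oxooxan-4-yl]acetic acid, via lactone malonic acid 13 (not isolated)
Conditions: H2 (1 atm), 10% Pd/C, EtOAc, rt; filter; toluene, 110 °C
Reagents that add atoms: none
Why: Hydrogenolysis of the benzyl esters followed by thermal decarboxylation of the malonic acid gives the acetic acid arm under neutral conditions that spare lactone and silyl ether.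

Step 9
Reactants: 14 2-[(2S,3R,4R)-3-(TBDPS-oxymethyl)-2-methyl-6-oxooxan-4-yl]acetic acid
Product: 15 2-[(2S,3R,4S)-3-(TBDPS-oxymethyl)-5-(hydroxymethylidene)-2-methyl-6-oxooxan-4-yl]acetic acid (enol form of the α‑formyl lactone)
Conditions: LiN(iPr)2 (LDA, 2.3 equiv), THF, −78 °C; HCO2Me (5 equiv), −78 → −20 °C; 1 M HCl
Reagents that add atoms: methyl formate, COC=O
Why: Crossed Claisen condensation (formylation): the first equivalent of base makes the lithium carboxylate, whose α‑protons are far less acidic, so the second enolises only the lactone α‑CH2, and this regiochemistry fixes which arm enters the new ring and hence the C4 configuration.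

Step 10
Reactants: 15 2-[(2S,3R,4S)-3-(TBDPS-oxymethyl)-5-(hydroxymethylidene)-2-methyl-6-oxooxan-4-yl]acetic acid
Product: 17 methyl (2S,3R,4S)-3-(TBDPS-oxymethyl)-4-(2-methoxy-2-oxoethyl)-2-methyl-3,4-dihydro-2H-pyran-5-carboxylate, via cyclic methyl acetal 16 (not isolated)
Conditions: HCl (0.3 M in MeOH), rt; concentrate; PPTS (0.3 equiv), toluene, 100 °C
Reagents that add atoms: methanol, CO
Why: Acyl‑lactone (Korte) rearrangement: acid methanolysis opens the lactone by acyl–oxygen cleavage (C2–O retained), the freed C2 hydroxyl closes onto the formyl carbon as a methyl acetal, and loss of methanol gives the conjugated β‑alkoxyacrylate, with Fischer esterification of the side‑chain acid alongside.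

Step 11
Reactants: 17 methyl (2S,3R,4S)-3-(TBDPS-oxymethyl)-4-(2-methoxy-2-oxoethyl)-2-methyl-3,4-dihydro-2H-pyran-5-carboxylate
Product: 18 2-[(2S,3R,4S)-3-(TBDPS-oxymethyl)-5-(methoxycarbonyl)-2-methyl-3,4-dihydro-2H-pyran-4-yl]acetic acid
Conditions: LiOH·H2O (1.2 equiv), THF/H2O (3:1), 0 °C; then 1 M HCl to pH 3
Reagents that add atoms: lithium hydroxide, [Li+].[OH-]
Why: Chemoselective saponification: the unhindered aliphatic methyl ester is hydrolysed while the vinylogous carbonate (β‑alkoxyacrylate) ester is deactivated by the ring oxygen.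

Step 12
Reactants: 19 3,4-dihydroxyphenylacetic acid
Product: 20 benzyl 2-[3,4-bis(benzyloxy)phenyl]acetate
Conditions: BnBr (3.3 equiv), K2CO3, DMF, 60 °C, N2
Reagents that add atoms: benzyl bromide, BrCc1ccccc1
Why: Williamson‑type SN2 O‑alkylation of both phenoxides and the carboxylate protects the catechol in one operation.

Step 13
Reactants: 20 benzyl 2-[3,4-bis(benzyloxy)phenyl]acetate
Product: 21 2-[3,4-bis(benzyloxy)phenyl]ethanol
Conditions: LiAlH4, THF, 0 °C → rt
Reagents that add atoms: none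
Why: Hydride reduction of the ester gives the primary alcohol while aryl benzyl ethers are inert.

Step 14
Reactants: 18 2-[(2S,3R,4S)-3-(TBDPS-oxymethyl)-5-(methoxycarbonyl)-2-methyl-3,4-dihydro-2H-pyran-4-yl]acetic acid; 21 2-[3,4-bis(benzyloxy)phenyl]ethanol
Product: 22 methyl (2S,3R,4S)-4-{2-[2-(3,4-bis(benzyloxy)phenyl)ethoxy]-2-oxoethyl}-3-(TBDPS-oxymethyl)-2-methyl-3,4-dihydro-2H-pyran-5-carboxylate
Conditions: EDC·HCl, DMAP (0.2 equiv), CH2Cl2, 0 °C → rt
Reagents that add atoms: none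
Why: Steglich esterification of an unhindered acid with a primary alcohol is dependable, and no epimerisable centre is present at this stage.

Step 15
Reactants: 22 methyl (2S,3R,4S)-4-{2-[2-(3,4-bis(benzyloxy)phenyl)ethoxy]-2-oxoethyl}-3-(TBDPS-oxymethyl)-2-methyl-3,4-dihydro-2H-pyran-5-carboxylate
Product: 23 methyl (2S,3R,4S)-4-{2-[2-(3,4-bis(benzyloxy)phenyl)ethoxy]-2-oxoethyl}-3-(hydroxymethyl)-2-methyl-3,4-dihydro-2H-pyran-5-carboxylate
Conditions: HF·pyridine, pyridine, THF, 0 °C → rt; use at once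
Reagents that add atoms: none
Why: Fluoride desilylation under buffered, weakly acidic conditions frees the primary alcohol, and lactonisation onto the trans‑disposed ester arm is slow because both groups sit pseudoaxial and anti.

Step 16
Reactants: 23 methyl (2S,3R,4S)-4-{2-[2-(3,4-bis(benzyloxy)phenyl)ethoxy]-2-oxoethyl}-3-(hydroxymethyl)-2-methyl-3,4-dihydro-2H-pyran-5-carboxylate
Product: 24 methyl (2S,3S,4S)-4-{2-[2-(3,4-bis(benzyloxy)phenyl)ethoxy]-2-oxoethyl}-3-formyl-2-methyl-3,4-dihydro-2H-pyran-5-carboxylate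
Conditions: Dess–Martin periodinane (1.3 equiv), CH2Cl2, 0 °C → rt; Na2S2O3/NaHCO3 work‑up, short silica plug
Reagents that add atoms: none
Why: Dess–Martin oxidation is mild and non‑basic, so the α‑stereocentre of the β‑alkoxy aldehyde is neither epimerised nor lost by retro‑oxa‑Michael opening.

Step 17
Reactants: 24 methyl (2S,3S,4S)-4-{2-[2-(3,4-bis(benzyloxy)phenyl)ethoxy]-2-oxoethyl}-3-formyl-2-methyl-3,4-dihydro-2H-pyran-5-carboxylate
Product: 25 methyl (2S,3S,4S)-4-{2-[2-(3,4-dihydroxyphenyl)ethoxy]-2-oxoethyl}-3-formyl-2-methyl-3,4-dihydro-2H-pyran-5-carboxylate (CNP0172886.2)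
Conditions: H2 (1 atm), 10% Pd/C, EtOAc, rt, 1–2 h; filter under argon
Reagents that add atoms: none
Why: Hydrogenolysis of aryl benzyl ethers is fast and neutral, far faster than reduction of the aliphatic aldehyde or of the push–pull β‑alkoxyacrylate alkene, so the catechol is released without disturbing C3.

**Compound list**
1 | (S)-4-benzyloxazolidin-2-one | O=C1N[C@@H](Cc2ccccc2)CO1 | starting material
2 | (E)-but-2-enoyl chloride | C/C=C/C(Cl)=O | starting material
3 | (S)-4-benzyl-3-[(E)-but-2-enoyl]oxazolidin-2-one | C/C=C/C(=O)N1[C@@H](Cc2ccccc2)COC1=O | intermediate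
4 | acetaldehyde | CC=O | starting material
5 | (S)-4-benzyl-3-[(1Z)-1-(dibutylboranyloxy)buta-1,3-dienyl]oxazolidin-2-one (boron dienolate) | C=C/C=C(\OB(CCCC)CCCC)N1[C@@H](Cc2ccccc2)COC1=O | intermediate
6 | (S)-4-benzyl-3-[(2S,3R)-2-ethenyl-3-hydroxybutanoyl]oxazolidin-2-one | O[C@H](C)[C@@H](C(=O)N1[C@@H](Cc2ccccc2)COC1=O)C=C | intermediate
7 | (2R,3R)-2-ethenylbutane-1,3-diol | O[C@H](C)[C@@H](CO)C=C | intermediate
8 | (2R,3R)-3-{[tert-butyl(diphenyl)silyl]oxymethyl}pent-4-en-2-ol | O[C@H](C)[C@@H](CO[Si](c1ccccc1)(c1ccccc1)C(C)(C)C)C=C | intermediate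
9 | (2S,3R)-3-{[tert-butyl(diphenyl)silyl]oxymethyl}pent-4-en-2-yl prop-2-enoate | C=CC(=O)O[C@@H](C)[C@@H](CO[Si](c1ccccc1)(c1ccccc1)C(C)(C)C)C=C | intermediate
10 | (5R,6S)-5-{[tert-butyl(diphenyl)silyl]oxymethyl}-6-methyl-5,6-dihydro-2H-pyran-2-one | O=C1O[C@@H](C)[C@@H](CO[Si](c2ccccc2)(c2ccccc2)C(C)(C)C)C=C1 | intermediate
11 | dibenzyl malonate | O=C(CC(=O)OCc1ccccc1)OCc1ccccc1 | starting material
12 | dibenzyl 2-[(2S,3R,4R)-3-{[tert-butyl(diphenyl)silyl]oxymethyl}-2-methyl-6-oxooxan-4-yl]propanedioate | O=C1O[C@@H](C)[C@@H](CO[Si](c2ccccc2)(c2ccccc2)C(C)(C)C)[C@H](C(C(=O)OCc2ccccc2)C(=O)OCc2ccccc2)C1 | intermediate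
13 | 2-[(2S,3R,4R)-3-{[tert-butyl(diphenyl)silyl]oxymethyl}-2-methyl-6-oxooxan-4-yl]propanedioic acid | O=C1O[C@@H](C)[C@@H](CO[Si](c2ccccc2)(c2ccccc2)C(C)(C)C)[C@H](C(C(=O)O)C(=O)O)C1 | intermediate
14 | 2-[(2S,3R,4R)-3-{[tert-butyl(diphenyl)silyl]oxymethyl}-2-methyl-6-oxooxan-4-yl]acetic acid | O=C1O[C@@H](C)[C@@H](CO[Si](c2ccccc2)(c2ccccc2)C(C)(C)C)[C@H](CC(=O)O)C1 | intermediate
15 | 2-[(2S,3R,4S)-3-{[tert-butyl(diphenyl)silyl]oxymethyl}-5-(hydroxymethylidene)-2-methyl-6-oxooxan-4-yl]acetic acid (alkene geometry not defined) | O=C1O[C@@H](C)[C@@H](CO[Si](c2ccccc2)(c2ccccc2)C(C)(C)C)[C@H](CC(=O)O)C1=CO | intermediate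
16 | methyl (2S,3R,4S)-3-{[tert-butyl(diphenyl)silyl]oxymethyl}-6-methoxy-4-(2-methoxy-2-oxoethyl)-2-methyloxane-5-carboxylate (epimer mixture at C5 and C6) | COC(=O)C1C(OC)O[C@@H](C)[C@@H](CO[Si](c2ccccc2)(c2ccccc2)C(C)(C)C)[C@@H]1CC(=O)OC | intermediate
17 | methyl (2S,3R,4S)-3-{[tert-butyl(diphenyl)silyl]oxymethyl}-4-(2-methoxy-2-oxoethyl)-2-methyl-3,4-dihydro-2H-pyran-5-carboxylate | COC(=O)C1=CO[C@@H](C)[C@@H](CO[Si](c2ccccc2)(c2ccccc2)C(C)(C)C)[C@@H]1CC(=O)OC | intermediate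
18 | 2-[(2S,3R,4S)-3-{[tert-butyl(diphenyl)silyl]oxymethyl}-5-(methoxycarbonyl)-2-methyl-3,4-dihydro-2H-pyran-4-yl]acetic acid | COC(=O)C1=CO[C@@H](C)[C@@H](CO[Si](c2ccccc2)(c2ccccc2)C(C)(C)C)[C@@H]1CC(=O)O | intermediate
19 | 3,4-dihydroxyphenylacetic acid | OC(=O)Cc1ccc(O)c(O)c1 | starting material
20 | benzyl 2-[3,4-bis(benzyloxy)phenyl]acetate | O=C(Cc1ccc(OCc2ccccc2)c(OCc2ccccc2)c1)OCc1ccccc1 | intermediate
21 | 2-[3,4-bis(benzyloxy)phenyl]ethanol | OCCc1ccc(OCc2ccccc2)c(OCc2ccccc2)c1 | intermediate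
22 | methyl (2S,3R,4S)-4-{2-[2-(3,4-bis(benzyloxy)phenyl)ethoxy]-2-oxoethyl}-3-{[tert-butyl(diphenyl)silyl]oxymethyl}-2-methyl-3,4-dihydro-2H-pyran-5-carboxylate | COC(=O)C1=CO[C@@H](C)[C@@H](CO[Si](c2ccccc2)(c2ccccc2)C(C)(C)C)[C@@H]1CC(=O)OCCc1ccc(OCc2ccccc2)c(OCc2ccccc2)c1 | intermediate
23 | methyl (2S,3R,4S)-4-{2-[2-(3,4-bis(benzyloxy)phenyl)ethoxy]-2-oxoethyl}-3-(hydroxymethyl)-2-methyl-3,4-dihydro-2H-pyran-5-carboxylate | COC(=O)C1=CO[C@@H](C)[C@@H](CO)[C@@H]1CC(=O)OCCc1ccc(OCc2ccccc2)c(OCc2ccccc2)c1 | intermediate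
24 | methyl (2S,3S,4S)-4-{2-[2-(3,4-bis(benzyloxy)phenyl)ethoxy]-2-oxoethyl}-3-formyl-2-methyl-3,4-dihydro-2H-pyran-5-carboxylate | COC(=O)C1=CO[C@@H](C)[C@@H](C=O)[C@@H]1CC(=O)OCCc1ccc(OCc2ccccc2)c(OCc2ccccc2)c1 | intermediate
25 | methyl (2S,3S,4S)-4-{2-[2-(3,4-dihydroxyphenyl)ethoxy]-2-oxoethyl}-3-formyl-2-methyl-3,4-dihydro-2H-pyran-5-carboxylate | COC(=O)C1=CO[C@@H](C)[C@@H](C=O)[C@@H]1CC(=O)OCCc1ccc(O)c(O)c1 | target

**Step count**
Total: 17 steps. Longest linear sequence: 15 steps (steps 1–11 and 14–17); the alcohol fragment takes 2 steps (12–13).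

**Three steps most likely to fail, with fallbacks**

Step 5 (Mitsunobu with acrylic acid on a β‑branched secondary alcohol; risks are elimination to the diene and phosphine‑induced acrylate oligomerisation). Fallback, setting out from 8 and returning at 9: separate the inversion from the acylation. Mitsunobu reaction of 8 with the more acidic, non‑polymerisable 4‑nitrobenzoic acid (PPh3, DIAD, toluene, 0 °C → rt) gives the inverted ester (2S,3R)-3-(TBDPS-oxymethyl)pent-4-en-2-yl 4-nitrobenzoate F1. Methanolysis (K2CO3, MeOH, 0 °C) frees the inverted alcohol (2S,3R)-3-(TBDPS-oxymethyl)pent-4-en-2-ol F2. Ordinary acylation with acryloyl chloride (Et3N, DMAP cat., CH2Cl2, −20 °C) then gives 9.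

Step 9 (formylation through a carboxylate/lactone‑enolate dianion; risks are poor solubility or incomplete site selectivity). Fallback, setting out from 12 and returning at 18: formylate before the malonate is unmasked, so that the malonate protects itself as its enolate. Treating 12 with NaH (1.05 equiv), then LiN(iPr)2 (1.2 equiv, THF, −78 °C) and methyl formate gives dibenzyl 2-[(2S,3R,4R)-3-(TBDPS-oxymethyl)-5-(hydroxymethylidene)-2-methyl-6-oxooxan-4-yl]propanedioate F3. The conditions of step 10 convert it, through the cyclic methyl acetal dibenzyl 2-[(2S,3R,4S)-3-(TBDPS-oxymethyl)-6-methoxy-5-(methoxycarbonyl)-2-methyloxan-4-yl]propanedioate F4, into dibenzyl 2-[(2S,3R,4R)-3-(TBDPS-oxymethyl)-5-(methoxycarbonyl)-2-methyl-3,4-dihydro-2H-pyran-4-yl]propanedioate F5. Hydrogenolysis (H2, Pd/C, EtOAc) gives 2-[(2S,3R,4R)-3-(TBDPS-oxymethyl)-5-(methoxycarbonyl)-2-methyl-3,4-dihydro-2H-pyran-4-yl]propanedioic acid F6, which decarboxylates in toluene at 105 °C to 18. Steps 8–11 are not needed on this path.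

Step 15 (the freed primary alcohol could lactonise onto the neighbouring ester arm and expel the hydroxytyrosol unit). Fallback, setting out from 18 and returning at 24: unmask and oxidise while the arm is still a carboxylate, which cannot be attacked by the alcohol, and esterify last under neutral conditions. Acid 18 with Bu4NF (2.5 equiv, THF, rt) and careful acidification at 0 °C gives 2-[(2S,3R,4S)-3-(hydroxymethyl)-5-(methoxycarbonyl)-2-methyl-3,4-dihydro-2H-pyran-4-yl]acetic acid F7. Dess–Martin oxidation gives 2-[(2S,3S,4S)-3-formyl-5-(methoxycarbonyl)-2-methyl-3,4-dihydro-2H-pyran-4-yl]acetic acid F8. Mitsunobu esterification of F8 with alcohol 21 (PPh3, DIAD, THF, 0 °C) gives 24.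

**Further compounds**
F1 | step 5 | (2S,3R)-3-{[tert-butyl(diphenyl)silyl]oxymethyl}pent-4-en-2-yl 4-nitrobenzoate | O=C(O[C@@H](C)[C@@H](CO[Si](c1ccccc1)(c1ccccc1)C(C)(C)C)C=C)c1ccc([N+](=O)[O-])cc1
F2 | step 5 | (2S,3R)-3-{[tert-butyl(diphenyl)silyl]oxymethyl}pent-4-en-2-ol | O[C@@H](C)[C@@H](CO[Si](c1ccccc1)(c1ccccc1)C(C)(C)C)C=C
F3 | step 9 | dibenzyl 2-[(2S,3R,4R)-3-{[tert-butyl(diphenyl)silyl]oxymethyl}-5-(hydroxymethylidene)-2-methyl-6-oxooxan-4-yl]propanedioate | O=C1O[C@@H](C)[C@@H](CO[Si](c2ccccc2)(c2ccccc2)C(C)(C)C)[C@H](C(C(=O)OCc2ccccc2)C(=O)OCc2ccccc2)C1=CO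
F4 | step 9 | dibenzyl 2-[(2S,3R,4S)-3-{[tert-butyl(diphenyl)silyl]oxymethyl}-6-methoxy-5-(methoxycarbonyl)-2-methyloxan-4-yl]propanedioate (epimer mixture at C5 and C6) | COC(=O)C1C(OC)O[C@@H](C)[C@@H](CO[Si](c2ccccc2)(c2ccccc2)C(C)(C)C)[C@@H]1C(C(=O)OCc3ccccc3)C(=O)OCc3ccccc3
F5 | step 9 | dibenzyl 2-[(2S,3R,4R)-3-{[tert-butyl(diphenyl)silyl]oxymethyl}-5-(methoxycarbonyl)-2-methyl-3,4-dihydro-2H-pyran-4-yl]propanedioate | COC(=O)C1=CO[C@@H](C)[C@@H](CO[Si](c2ccccc2)(c2ccccc2)C(C)(C)C)[C@@H]1C(C(=O)OCc3ccccc3)C(=O)OCc3ccccc3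
F6 | step 9 | 2-[(2S,3R,4R)-3-{[tert-butyl(diphenyl)silyl]oxymethyl}-5-(methoxycarbonyl)-2-methyl-3,4-dihydro-2H-pyran-4-yl]propanedioic acid | COC(=O)C1=CO[C@@H](C)[C@@H](CO[Si](c2ccccc2)(c2ccccc2)C(C)(C)C)[C@@H]1C(C(=O)O)C(=O)O
F7 | step 15 | 2-[(2S,3R,4S)-3-(hydroxymethyl)-5-(methoxycarbonyl)-2-methyl-3,4-dihydro-2H-pyran-4-yl]acetic acid | COC(=O)C1=CO[C@@H](C)[C@@H](CO)[C@@H]1CC(=O)O
F8 | step 15 | 2-[(2S,3S,4S)-3-formyl-5-(methoxycarbonyl)-2-methyl-3,4-dihydro-2H-pyran-4-yl]acetic acid | COC(=O)C1=CO[C@@H](C)[C@@H](C=O)[C@@H]1CC(=O)O
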